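**Retrosynthetic overview**

1. The target is read as a (2R,3S,4R) 2,3-trans-3,4-trans 4-arylflavan-3-ol (upper unit) and a (2R,3S) 2,3-trans flavan-3-ol (lower unit) that share one catechol ring. The strategy rests on that ring: its C1' is C2 of the lower pyran and the adjacent C6' holds C4 of the upper pyran, and each of these two carbons is one end of a 1,3-diarylallyl unit whose other aryl group is a 2-hydroxy-4-oxyphenyl ring A.
2. Last disconnections: the six benzyl ethers, then the C3–O and C4–H bonds of both pyran rings, which come from a twofold syn hydroboration of a bis(flav-3-ene) anti to each C2 aryl group.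
3. Key disconnection: both pyran O1–C2 bonds, leading back to an acyclic, stereorandom bis(allylic alcohol) that is ionised at both carbinols and closed twice under one chiral Brønsted acid.
4. The bis(carbinol) comes from an enal–enone built on the central ring plus two ring-A aryllithiums. The hub comes from a 2-bromo-4,5-bis(benzyloxy)acetophenone by Heck vinylation and Claisen–Schmidt condensation.
5. Ring order: all five benzene rings are bought; the upper and then the lower pyran ring close in the same operation (step 8), and no ring forms afterwards.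

Key step: step 8

Assumption: one enantiomer of the phosphoramide is taken to give the C2 configuration drawn for 14; it is chosen by trial in a single-arm model closure.
Remark on descriptors: C2 reads S in the chromenes 13 and 14 and R in 16 and 17 only because the CIP ranking of C3 changes on oxygenation; the spatial arrangement is the same.

**Route**

Step 1
Reactants: 1 3,4-dihydroxyacetophenone
Product: 2 1-[3,4-bis(benzyloxy)phenyl]ethanone
Conditions: BnBr (2.3 equiv), K2CO3 (3 equiv), DMF, 60 °C
Reagents that add atoms: benzyl bromide, BrCc1ccccc1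
Why: Williamson etherification of both catechol phenoxides with a carbonate base that is too weak to enolise and C-alkylate the methyl ketone.

Step 2
Reactants: 2 1-[3,4-bis(benzyloxy)phenyl]ethanone
Product: 3 1-[4,5-bis(benzyloxy)-2-bromophenyl]ethanone
Conditions: NBS (1.05 equiv), MeCN, rt, dark
Reagents that add atoms: N-bromosuccinimide, O=C1CCC(=O)N1Br
Why: Electrophilic aromatic bromination with NBS in a polar aprotic medium goes to the ring position para to the 3-benzyloxy group (the 4-benzyloxy group is deactivated by conjugation with the para acetyl group), and the absence of acid or radical initiation keeps the acetyl side chain unbrominated.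

Step 3
Reactants: 3 1-[4,5-bis(benzyloxy)-2-bromophenyl]ethanone; 4 acrolein diethyl acetal
Product: 5 1-{4,5-bis(benzyloxy)-2-[(E)-3,3-diethoxyprop-1-enyl]phenyl}ethanone
Conditions: Pd(OAc)2 (5 mol %), n-Bu4NOAc (2 equiv), K2CO3 (1.5 equiv), KCl (1 equiv), DMF, 90 °C; aqueous NaHCO3 work-up, Et3N-deactivated silica
Reagents that add atoms: none
Why: Heck–Mizoroki vinylation under phosphine-free tetraalkylammonium acetate conditions, in which oxidative addition to zerovalent palladium is helped by the ortho acetyl group and syn β-hydride elimination toward the benzylic hydrogen gives the E-alkene while the base-stable acetal stays in place.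

Step 4
Reactants: 5 1-{4,5-bis(benzyloxy)-2-[(E)-3,3-diethoxyprop-1-enyl]phenyl}ethanone; 6 3,4-bis(benzyloxy)benzaldehyde
Product: 7 (E)-3-[3,4-bis(benzyloxy)phenyl]-1-{4,5-bis(benzyloxy)-2-[(E)-3,3-diethoxyprop-1-enyl]phenyl}prop-2-en-1-one
Conditions: KOH (50% aq., 3 equiv), EtOH/THF, rt
Reagents that add atoms: none
Why: Claisen–Schmidt condensation, in which the only enolisable site (the acetyl methyl) adds to the non-enolisable aldehyde 6 and E1cB loss of water gives the E-enone, the acetal keeping the latent enal out of the aldol manifold.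

Step 5
Reactants: 7 (E)-3-[3,4-bis(benzyloxy)phenyl]-1-{4,5-bis(benzyloxy)-2-[(E)-3,3-diethoxyprop-1-enyl]phenyl}prop-2-en-1-one
Product: 8 (E)-3-{4,5-bis(benzyloxy)-2-[(E)-3-[3,4-bis(benzyloxy)phenyl]prop-2-enoyl]phenyl}prop-2-enal
Conditions: PPTS (10 mol %), acetone/H2O (10:1), rt
Reagents that add atoms: water, O
Why: Acid-catalysed acetal hydrolysis through the conjugated oxocarbenium ion is fast under conditions too mild to touch the chalcone or the benzyl ethers, and the E-geometry of both alkenes is kept.

Step 6
Reactants: 9 4-bromoresorcinol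
Product: 10 5-(benzyloxy)-2-bromophenol
Conditions: BnBr (1.0 equiv), K2CO3 (1.0 equiv), acetone, rt
Reagents that add atoms: benzyl bromide, BrCc1ccccc1
Why: Williamson monoalkylation with one equivalent of electrophile favours the hydroxyl para to bromine, since the phenoxide ortho to bromine is the more hindered and less nucleophilic one, and the regioisomer and the bis-ether are removed by chromatography.

Step 7
Reactants: 8 (E)-3-{4,5-bis(benzyloxy)-2-[(E)-3-[3,4-bis(benzyloxy)phenyl]prop-2-enoyl]phenyl}prop-2-enal; 10 5-(benzyloxy)-2-bromophenol (2.6 equiv)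
Product: 12 5-(benzyloxy)-2-[(E)-3-{4,5-bis(benzyloxy)-2-[(E)-1-[4-(benzyloxy)-2-hydroxyphenyl]-3-[3,4-bis(benzyloxy)phenyl]-1-hydroxyprop-2-enyl]phenyl}-1-hydroxyprop-2-enyl]phenol (bis(allylic alcohol); all stereoisomers at the two carbinol carbons), via lithium 5-(benzyloxy)-2-lithiophenoxide 11 (not isolated)
Conditions: 10, n-BuLi (2 equiv per 10), THF, −78 to −20 °C; then 8, THF, −78 to −20 °C; pH 7 phosphate buffer; quick filtration through neutral alumina, used at once
Reagents that add atoms: none
Why: O-Deprotonation followed by bromine–lithium exchange gives the O,C-dilithio species 11, a hard aryllithium that adds 1,2 to the enal and to the non-enolisable aryl styryl ketone (kinetic carbonyl addition of aryllithiums to enones), and the two carbinol centres formed without control are of no consequence because both are ionised in step 8.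

Step 8
Reactants: 12 bis(allylic alcohol) (stereoisomer mixture)
Product: 14 (2S)-7-(benzyloxy)-4-{4,5-bis(benzyloxy)-2-[(2S)-7-(benzyloxy)-2H-chromen-2-yl]phenyl}-2-[3,4-bis(benzyloxy)phenyl]-2H-chromene (bis(flav-3-ene)), via upper-ring monochromene 13 (not isolated)
Conditions: 3,3'-bis(2,4,6-triisopropylphenyl)-1,1'-binaphthyl-2,2'-diyl N-triflylphosphoramide (10 mol %, the appropriate enantiomer for 14), 4 Å MS, toluene/CH2Cl2, −78 °C; Et3N quench at −78 °C; Et3N-deactivated silica
Reagents that add atoms: none
Why: Proposed new method: the phosphoramide protonates each carbinol and water leaves (the tertiary diaryl carbinol first), giving 1,3-diarylallyl cations, that is protonated vinyl ortho-quinone methides, which are stabilised by the ortho-hydroxy/para-benzyloxy ring A and by the para-benzyloxy group of the aryl ring at the far terminus, so that all stereoisomers of 12 funnel into the same planar ion pairs. The closest known reaction type is the chiral N-triflyl phosphoramide catalysed intramolecular allylic substitution of racemic 2-(1-hydroxy-1,3-diarylallyl)phenols to 2,4-diaryl-2H-chromenes, together with the classical acid closure of reduced 2'-hydroxychalcones to flav-3-enes; the extension lies in running it twice on one substrate and in the enantioselective closure of the arm that has no C4 substituent. Each pyran ring closes by attack of its phenol oxygen on the distal allyl terminus (SN1'-type 6-membered O–C closure, equally an oxa-6π electrocyclisation of the s-cis quinone methide): O1–C2 of the upper ring forms in 13 and O1–C2 of the lower ring in 14. Both C2 stereocentres are set by the chiral phosphoramide anion, which is hydrogen-bonded to the attacking phenol in the contact ion pair and leaves one face of the allyl terminus open, while the two carbinol centres of 12 vanish on ionisation. The step needs enantioface selection at two allyl termini and O-attack at C2 rather than C4; the latter is secured because attack at C4 would give a 4-membered ring, and the former is helped by two catalyst-controlled events on one molecule, which enrich the major diastereomer. Ring re-opening at C2, uncatalysed closure and indene formation between the neighbouring arms are held back by the low temperature and by the fast proximal phenol trap, and the central ring is only a spectator hub, so the C4–C6' bond that a flavan-4-yl cation would not form is already in place.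

Step 9
Reactants: 14 bis(flav-3-ene)
Product: 16 (2R,3S,4R)-7-(benzyloxy)-4-{4,5-bis(benzyloxy)-2-[(2R,3S)-7-(benzyloxy)-3-hydroxy-3,4-dihydro-2H-chromen-2-yl]phenyl}-2-[3,4-bis(benzyloxy)phenyl]-3,4-dihydro-2H-chromen-3-ol (hexa-O-benzyl ether of the target), via bis(alkylborane) 15 (not isolated)
Conditions: BH3·THF (6 equiv), THF, 0 °C to rt; then 3 M NaOH, 30% H2O2, 0 °C to rt
Reagents that add atoms: hydrogen peroxide, OO
Why: Brown hydroboration–oxidation, which is established for flav-3-enes and 4-arylflav-3-enes, places boron on C3 (β to the electron-rich ring A in both rings) and delivers H and B syn on the face anti to each C2 aryl group, so that oxidation with retention sets C3 of the lower ring (2,3-trans) and C3 and C4 of the upper ring (2,3-trans-3,4-trans) from the C2 centres.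

Step 10
Reactants: 16 hexa-O-benzyl ether of the target
Product: 17 (2R,3S,4R)-2-(3,4-dihydroxyphenyl)-4-{2-[(2R,3S)-3,7-dihydroxy-3,4-dihydro-2H-chromen-2-yl]-4,5-dihydroxyphenyl}-3,4-dihydro-2H-chromene-3,7-diol (CNP0244903.3)
Conditions: H2 (1 atm), Pd(OH)2/C, THF/MeOH, rt; filtration under argon
Reagents that add atoms: none
Why: Catalytic hydrogenolysis cleaves the six aryl benzyl ethers under neutral conditions in which the benzylic C2–O1 bonds and the doubly benzylic C4–H of flavan-3-ols are known to persist, so no stereocentre is touched.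

**Compound list**

1 | 3,4-dihydroxyacetophenone | CC(=O)c1ccc(O)c(O)c1 | starting material
2 | 1-[3,4-bis(benzyloxy)phenyl]ethanone | CC(=O)c1ccc(OCc2ccccc2)c(OCc2ccccc2)c1 | intermediate
3 | 1-[4,5-bis(benzyloxy)-2-bromophenyl]ethanone | CC(=O)c1cc(OCc2ccccc2)c(OCc2ccccc2)cc1Br | intermediate
4 | acrolein diethyl acetal (3,3-diethoxyprop-1-ene) | C=CC(OCC)OCC | starting material
5 | 1-{4,5-bis(benzyloxy)-2-[(E)-3,3-diethoxyprop-1-enyl]phenyl}ethanone | CC(=O)c1cc(OCc2ccccc2)c(OCc2ccccc2)cc1/C=C/C(OCC)OCC | intermediate
6 | 3,4-bis(benzyloxy)benzaldehyde | O=Cc1ccc(OCc2ccccc2)c(OCc2ccccc2)c1 | starting material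
7 | (E)-3-[3,4-bis(benzyloxy)phenyl]-1-{4,5-bis(benzyloxy)-2-[(E)-3,3-diethoxyprop-1-enyl]phenyl}prop-2-en-1-one | CCOC(OCC)/C=C/c1cc(OCc2ccccc2)c(OCc2ccccc2)cc1C(=O)/C=C/c1ccc(OCc2ccccc2)c(OCc2ccccc2)c1 | intermediate
8 | (E)-3-{4,5-bis(benzyloxy)-2-[(E)-3-[3,4-bis(benzyloxy)phenyl]prop-2-enoyl]phenyl}prop-2-enal | O=C/C=C/c1cc(OCc2ccccc2)c(OCc2ccccc2)cc1C(=O)/C=C/c1ccc(OCc2ccccc2)c(OCc2ccccc2)c1 | intermediate
9 | 4-bromoresorcinol (4-bromobenzene-1,3-diol) | Oc1ccc(Br)c(O)c1 | starting material
10 | 5-(benzyloxy)-2-bromophenol | Oc1cc(OCc2ccccc2)ccc1Br | intermediate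
11 | lithium 5-(benzyloxy)-2-lithiophenoxide | [Li]Oc1cc(OCc2ccccc2)ccc1[Li] | intermediate
12 | 5-(benzyloxy)-2-[(E)-3-{4,5-bis(benzyloxy)-2-[(E)-1-[4-(benzyloxy)-2-hydroxyphenyl]-3-[3,4-bis(benzyloxy)phenyl]-1-hydroxyprop-2-enyl]phenyl}-1-hydroxyprop-2-enyl]phenol, all carbinol stereoisomers | OC(/C=C/c1cc(OCc2ccccc2)c(OCc2ccccc2)cc1C(O)(/C=C/c1ccc(OCc2ccccc2)c(OCc2ccccc2)c1)c1ccc(OCc2ccccc2)cc1O)c1ccc(OCc2ccccc2)cc1O | intermediate
13 | 5-(benzyloxy)-2-[(E)-3-{4,5-bis(benzyloxy)-2-[(2S)-7-(benzyloxy)-2-[3,4-bis(benzyloxy)phenyl]-2H-chromen-4-yl]phenyl}-1-hydroxyprop-2-enyl]phenol, carbinol centre uncontrolled | OC(/C=C/c1cc(OCc2ccccc2)c(OCc2ccccc2)cc1C1=C[C@@H](c2ccc(OCc3ccccc3)c(OCc3ccccc3)c2)Oc2cc(OCc3ccccc3)ccc12)c1ccc(OCc2ccccc2)cc1O | intermediate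
14 | (2S)-7-(benzyloxy)-4-{4,5-bis(benzyloxy)-2-[(2S)-7-(benzyloxy)-2H-chromen-2-yl]phenyl}-2-[3,4-bis(benzyloxy)phenyl]-2H-chromene | c1ccccc1COc1ccc2c(c1)O[C@H](c1cc(OCc3ccccc3)c(OCc3ccccc3)cc1C1=C[C@@H](c3ccc(OCc4ccccc4)c(OCc4ccccc4)c3)Oc3cc(OCc4ccccc4)ccc13)C=C2 | intermediate
15 | bis(alkylborane): compound 16 with a BH2 group in place of each 3-hydroxyl, same spatial arrangement | c1ccccc1COc1ccc2c(c1)O[C@H](c1cc(OCc3ccccc3)c(OCc3ccccc3)cc1[C@@H]1c3ccc(OCc4ccccc4)cc3O[C@H](c3ccc(OCc4ccccc4)c(OCc4ccccc4)c3)[C@H]1B)[C@@H](B)C2 | intermediate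
16 | (2R,3S,4R)-7-(benzyloxy)-4-{4,5-bis(benzyloxy)-2-[(2R,3S)-7-(benzyloxy)-3-hydroxy-3,4-dihydro-2H-chromen-2-yl]phenyl}-2-[3,4-bis(benzyloxy)phenyl]-3,4-dihydro-2H-chromen-3-ol | c1ccccc1COc1ccc2c(c1)O[C@H](c1cc(OCc3ccccc3)c(OCc3ccccc3)cc1[C@@H]1c3ccc(OCc4ccccc4)cc3O[C@H](c3ccc(OCc4ccccc4)c(OCc4ccccc4)c3)[C@H]1O)[C@@H](O)C2 | intermediate
17 | (2R,3S,4R)-2-(3,4-dihydroxyphenyl)-4-{2-[(2R,3S)-3,7-dihydroxy-3,4-dihydro-2H-chromen-2-yl]-4,5-dihydroxyphenyl}-3,4-dihydro-2H-chromene-3,7-diol | Oc1ccc2c(c1)O[C@H](c1cc(O)c(O)cc1[C@@H]1c3ccc(O)cc3O[C@H](c3ccc(O)c(O)c3)[C@H]1O)[C@@H](O)C2 | target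

**Step count and risks**

Total step count: 10. Longest linear sequence: 9 steps (steps 1, 2, 3, 4, 5, 7, 8, 9, 10, from 1 to 17); step 6 is a one-step side branch.

Steps most likely to fail:

1. Step 8 (the step that carries the label). What may go wrong: incomplete enantioface discrimination at one or both allyl termini, above all on the arm without a C4 substituent; erosion of configuration through acid-reversible ring opening at C2; and uncatalysed closure before the catalyst engages. The fallback uses known chemistry only, sets out from 12 and comes back at 16. Both rings are closed without stereocontrol by the classical acid closure (PPTS, CH2Cl2, 0 °C) to the bis(flav-3-ene) stereoisomer mixture F1. This is hydroborated and oxidised as in step 9 to the hexa-O-benzyl diol stereoisomer mixture F2, which should consist of two racemic diastereomers because each ring still relays its own C2. The diastereomers are separated on silica and the enantiomers by preparative HPLC on amylose tris(3,5-dimethylphenylcarbamate); the (2R,3S,4R)/(2R,3S) isomer is 16.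

2. Step 7. What may go wrong: conjugate addition at the enone competing with carbonyl addition; stalling after the aldehyde has reacted because the polyanionic intermediate aggregates or precipitates; and premature, uncontrolled ring closure of the free bis(phenol) during isolation. The fallback sets out from 10 and 8 and comes back at 12. Compound 10 is silylated (TIPSCl, imidazole, DMF) to [5-(benzyloxy)-2-bromophenoxy]tri(propan-2-yl)silane F3. Its monolithio species (n-BuLi, THF, −78 °C; the bulky silyl group resists O-to-C migration) is transmetalated with anhydrous CeCl3 and added to 8. This should give the bis(O-triisopropylsilyl) ether of the bis(allylic alcohol) F4, which has no free phenol and tolerates chromatography. n-Bu4NF in THF at 0 °C then frees both phenols under basic conditions and gives 12, used at once in step 8.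

3. Step 9. What may go wrong: incomplete addition at the hindered trisubstituted C3=C4 bond of the upper ring; leakage of boron to the benzylic C4 of the lower ring; and opening of the labile C2–O bonds by the Lewis-acidic borane. The fallback sets out from 14 and comes back at 16. It replaces the electrophilic borane by a copper-catalysed borylcupration–protonation: (IPr)CuCl with IPr = 1,3-bis(2,6-diisopropylphenyl)imidazol-2-ylidene, NaOt-Bu, B2pin2, MeOH, THF, rt. The nucleophilic Cu–B unit adds syn, copper at the benzylic C4 and boron at C3, anti to each C2 aryl group, and methanol protonates C4 with retention, giving the bis(pinacol boronate) F5. This addition is established for cyclic β-substituted styrenes such as the lower ring; the trisubstituted upper alkene is the more demanding site. NaBO3·4H2O in THF/H2O then oxidises both C–B bonds with retention to 16.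

**Further compounds**

F1 | step 8 | 7-(benzyloxy)-4-{4,5-bis(benzyloxy)-2-[7-(benzyloxy)-2H-chromen-2-yl]phenyl}-2-[3,4-bis(benzyloxy)phenyl]-2H-chromene, mixture of stereoisomers | c1ccccc1COc1ccc2c(c1)OC(c1cc(OCc3ccccc3)c(OCc3ccccc3)cc1C1=CC(c3ccc(OCc4ccccc4)c(OCc4ccccc4)c3)Oc3cc(OCc4ccccc4)ccc13)C=C2
F2 | step 8 | hexa-O-benzyl diol of the constitution of 16, mixture of two racemic diastereomers (2,3-trans lower ring, 2,3-trans-3,4-trans upper ring) | c1ccccc1COc1ccc2c(c1)OC(c1cc(OCc3ccccc3)c(OCc3ccccc3)cc1C1c3ccc(OCc4ccccc4)cc3OC(c3ccc(OCc4ccccc4)c(OCc4ccccc4)c3)C1O)C(O)C2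
F3 | step 7 | [5-(benzyloxy)-2-bromophenoxy]tri(propan-2-yl)silane | CC(C)[Si](Oc1cc(OCc2ccccc2)ccc1Br)(C(C)C)C(C)C
F4 | step 7 | bis(O-triisopropylsilyl) ether of the bis(allylic alcohol) 12, all carbinol stereoisomers | OC(/C=C/c1cc(OCc2ccccc2)c(OCc2ccccc2)cc1C(O)(/C=C/c1ccc(OCc2ccccc2)c(OCc2ccccc2)c1)c1ccc(OCc2ccccc2)cc1O[Si](C(C)C)(C(C)C)C(C)C)c1ccc(OCc2ccccc2)cc1O[Si](C(C)C)(C(C)C)C(C)C
F5 | step 9 | bis(pinacol boronate): compound 16 with a 4,4,5,5-tetramethyl-1,3,2-dioxaborolan-2-yl group in place of each 3-hydroxyl, same spatial arrangement | c1ccccc1COc1ccc2c(c1)O[C@H](c1cc(OCc3ccccc3)c(OCc3ccccc3)cc1[C@@H]1c3ccc(OCc4ccccc4)cc3O[C@H](c3ccc(OCc4ccccc4)c(OCc4ccccc4)c3)[C@H]1B1OC(C)(C)C(C)(C)O1)[C@@H](B1OC(C)(C)C(C)(C)O1)C2
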